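## Structural features

The target is a 20-norgibberellane. Ring A (C1–C5, C10) carries a cis-2,3-diol and the C4 methyl, and its C19 carboxyl is tied to C10 as a γ-lactone. Ring B (C5, C6, C8, C9, C10) carries the C7 acid on C6. Rings C and D share C8 and C13 as a bicyclo[3.2.1]octane in which the tertiary C13 alcohol sits next to the C16 exocyclic methylene. There are nine stereocentres: eight run in one chain C2–C3–C4–C5(–C6)–C10–C9–C8, and C13 is the ninth; C4 and C8 are all-carbon quaternary, C10 and C13 are fully substituted and oxygenated. Read literally, the SMILES puts H9 syn to the C10 lactone oxygen and anti to the C15–C16 bridge (the opposite of the usual plant-gibberellin pattern at C9), H5 anti to the lactone, the diol anti to the lactone bridge, and C7 trans to C4. The fragile groups are the allylic tertiary alcohol and exocyclic alkene pair (acid-induced skeletal shift), the β-hydroxy lactone (retro-aldol epimerisation at C3 in base) and the epimerisable C6. The real difficulty is the quaternary C8 inside the bridged C/D unit with the correct relation to C9 and C13, and then relaying that information across the flat ring B to C4, C5 and C10. The key step exploits the fact that C13 is a tertiary carbinol bonded to C16, as in the hydroxy-acid carbon of quinic acid: in a ring C chair an axial acyl group on C13 lies 1,3-diaxial to the axial hydrogen on C8, so a carbenoid at C15 can bridge C16 to C8 and close ring D.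

## Logic of the disconnections

33 to 29: the C16=C17 bond, the two C–O bonds at C2 and C3, the silyl ether and the ester methyl are removed. The acid-sensitive methylene and the retro-aldol-prone diol are best introduced last. This leaves a Δ2 alkene and a C16 ketone, and it demands a non-basic, ketone-selective methylenation and a dihydroxylation from the face opposite the lactone bridge.

29 to 26: the C10–O lactone bond and the C5–H bond are cut, and C6 is allowed to be epimeric. Both C5 and C10 then follow from the single C4 stereocentre of a 1,4-dihydrobenzoic acid by anti addition across C5=C10. The bridged lactone disappears; the demand is that the C19 carboxyl sits on the face that places the lactone oxygen syn to H9, and that C6 can afterwards be equilibrated to C7 trans to C4.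

26 to 25: the C4–C18 bond is cut and ring A is re-aromatised. Ring A becomes a benzoic acid, so the quaternary C4 is made from an sp2 carbon by reductive alkylation. The demand is facial control of the methylation by the only nearby stereocentre, C6.

25 to 20 (through 24–21): the C5–C6 bond of ring B is cut to an ester enolate and an aryl bromide, and the C11 oxygen is restored. This reduces the tetracycle to a bicyclo[3.2.1]octane carrying a CH2CO2Me arm on C8 and an aryl group on C9. The forward step needs these two groups gauche (trans-diequatorial on ring C), and the C16 ketone must be masked first, because its C15 enolate would compete for the aryl palladium and close an isomeric five-membered ring.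

20 and 19 to 18: the C8–C15 bond is cut (key step). The bridged bicycle collapses to a cyclohexane and the quaternary C8 becomes a C–H bond. The forward step needs the acyl group axial and cis to H8, and no other reachable C–H bond. An analogue of 18 with CH2 at C11 would offer a second syn-axial hydrogen that is the better hydride donor, because the wanted C8–H bond is β to an ester. Therefore the C11 oxygen left over from the enone is kept as an axial benzoate in 18 and 19 and is removed only after ring B is closed, when no aryl bromide is left to interfere with the radical deoxygenation.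

18 to 15 and 16: the C15–C16 bond is cut to a C13 carboxylic acid and a one-carbon diazo unit. This requires the C13 carboxyl to be distinguishable from the two methyl esters, so it is carried as an acid-labile ester from 7 to 14.

14 to 12, then to 10 and 11: the C11–O bond goes back to a ketone and the C9–C10 aryl–alkyl bond is cut. The ketone makes C9 nucleophilic and epimerisable, so the aryl group ends trans to the arm. The forward step needs a regiodefined enolate and reaction at C–I in preference to C–Br.

10 to 8 and 9: the C8–C6 bond is cut to an enone and an acetate enolate equivalent. The conjugate addition supplies the arm and the regiodefined enol ether together. Its demand is attack on the face of the C13 oxygen, which is the one relation that cannot be corrected later.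

8 to 1: only functional groups change. The C8 and C9 hydroxyls leave as an alkene, the C11 hydroxyl becomes the ketone, and C13 keeps its oxygen and carboxyl carbon. C13, C12, C11, C9, C8 and C14 are C1, C6, C5, C4, C3 and C2 of 1; this assignment, not its mirror image, leads to the enantiomer required.

## Other disconnections considered

Alternative 1: The cut is C4–C5 together with the C10–O lactone bond. In the forward step Mn(OAc)3 (with Cu(OAc)2 as co-oxidant) would oxidise the α-methyl β-keto ester A1 to the C4 radical, which adds 6-endo to C5 of the ring B alkene; the tertiary C10 radical is oxidised to the cation and trapped by the ester oxygen to give the 3-oxo lactone A2. In its favour, ring A, the lactone and the quaternary C4 form in one operation, and an oxygen arrives at C3. Against it here, the whole B/C/D tricycle with C8 and the methylene must already exist, so the hardest centre is not addressed; the C16=C17 alkene is a second radical acceptor; the face of attack at C5 relative to C6 and C9 is not secured in this C9 series; and the 2-hydroxyl still has to be placed cis next to a reduced C3. In comparison, alternative 1 is the better plan for ring A alone (one step against steps 19 to 21 here) and is equal in relying on substrate control at C4. It is weaker on structure, because ring D and C8 need a separate solution and a separate chiral entry, and probably weaker on overall step economy, because the diol needs more than one dihydroxylation.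

Alternative 2: The cut is C12–C13. In the forward step SmI2 would turn the primary iodide of the spiro keto iodide A3 into an alkylsamarium that adds to the C13 ketone, closing ring C and giving the bridgehead alcohol in the pentacycle A4. In its favour, there is no site-selectivity question, the tertiary alcohol forms unprotected with a configuration fixed by geometry, and a finished ring A with lactone and protected diol is tolerated. On the predictability of the ring-closing event and on convergence this alternative is the equal or the better of the chosen plan. Against it, the spiro quaternary C8 with its relation to C9 and C16 must be built first, which moves the central problem and does not remove it; the alkylsamarium may be protonated or may attack the C7 ester; the methylene has to be regenerated from the silyloxymethyl group in several steps; and quinic acid no longer maps onto C13. Overall step economy before and after the key step is therefore expected to be worse.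

Alternative 3: The cuts are C5–C10, C4–C19 and C19–O. In the forward step Cp2Ti(PMe3)2 would bind the C10 ketone and the tethered C4=C5 alkene of the keto alkene A5 as an oxatitanacycle, insert carbon monoxide and release the lactone A6, cis-fused to ring B. In its favour, three bonds and two rings form at once, and the cis fusion of lactone and ring B that the target needs is inherent in the metallacycle; in bonds per step it is better than the chosen plan. It is equal in that diastereoselectivity rests on substrate conformation. Against it, the reagent is stoichiometric and air-sensitive, the ketone is hindered and must ignore the C16 methylene, and A6 has C4 as a methine and lacks C3, so ring A still needs homologation of the acetal arm, an aldol-type closure at a hindered lactone enolate and oxygenation at C2. As in alternative 1 the C/D bicycle must come from elsewhere. Precedent for such hindered ketones is thinner than for carbenoid C–H insertion, and the route is expected to be longer.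

Key step: step 12

Remark on numbering: gibberellane numbers are used for ring C from step 1 on (C13, C12, C11, C9, C8, C14 = C1, C6, C5, C4, C3, C2 of 1).
Assumption: the target SMILES is taken literally (H9 syn to the C10 oxygen and anti to the C15–C16 bridge), and 9, 11 and 16 are taken as purchasable.
Assumption: C6 is epimerisable from step 14 to step 18; compounds 21 to 25 are drawn as the epimer expected at equilibrium (C7 on the face of H9).

Step 1
Reactants: 1 (−)-quinic acid
Product: 2 quinide [(1S,3R,4R,5R)-1,3,4-trihydroxy-6-oxabicyclo[3.2.1]octan-7-one]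
Conditions: p-TsOH·H2O (cat.), toluene/DMF, reflux, Dean–Stark
Reagents that add atoms: none
Why: Acid-catalysed lactonisation with azeotropic removal of water; only the C11 hydroxyl is cis to the carboxyl, so the bridged γ-lactone forms and the cis diol on C8/C9 stays free. No stereocentre is touched.

Step 2
Reactants: 2 quinide
Product: 3 quinide 3,4-O-thiocarbonate (cyclic thionocarbonate on the C8/C9 cis-diol)
Conditions: 1,1'-thiocarbonyldiimidazole (1.1 equiv), THF, 65 °C
Reagents that add atoms: 1,1'-thiocarbonyldiimidazole, S=C(n1ccnc1)n1ccnc1
Why: Thiocarbonylation closes a five-membered ring only on the cis-vicinal diol; the tertiary C13 alcohol does not react.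

Step 3
Reactants: 3 quinide 3,4-O-thiocarbonate
Product: 4 (1S,5R)-1-hydroxy-6-oxabicyclo[3.2.1]oct-3-en-7-one
Conditions: P(OMe)3, 110 °C
Reagents that add atoms: none
Why: Corey–Winter olefination: the phosphite takes the sulfur and the carbene cycloreverts with loss of CO2, a stereospecific syn elimination that gives the C8=C9 alkene. Both unwanted oxygens leave in one step and the allylic C11–O bond remains.

Step 4
Reactants: 4 (1S,5R)-1-hydroxy-6-oxabicyclo[3.2.1]oct-3-en-7-one
Product: 5 (1S,5R)-1-(tert-butyldimethylsilyloxy)-6-oxabicyclo[3.2.1]oct-3-en-7-one
Conditions: TBSOTf, 2,6-lutidine, CH2Cl2, 0 °C → rt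
Reagents that add atoms: tert-butyldimethylsilyl triflate, CC(C)(C)[Si](C)(C)OS(=O)(=O)C(F)(F)F
Why: Silylation of a tertiary alcohol needs the silyl triflate; the bulky ether later keeps the C13 oxygen away from the carbenoid and blocks α-ketol chemistry.

Step 5
Reactants: 5 (1S,5R)-1-(tert-butyldimethylsilyloxy)-6-oxabicyclo[3.2.1]oct-3-en-7-one
Product: 7 4-methoxybenzyl (1S,5R)-1-(tert-butyldimethylsilyloxy)-5-hydroxycyclohex-3-ene-1-carboxylate, via lithium carboxylate 6 (not isolated)
Conditions: LiOH (1.1 equiv), THF/H2O, 0 °C; evaporate; 4-MeOC6H4CH2Cl, Bu4NI (cat.), DMF, rt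
Reagents that add atoms: lithium hydroxide, [Li+].[OH-]; 4-methoxybenzyl chloride, COc1ccc(CCl)cc1
Why: Saponification of the strained lactone followed by SN2 O-alkylation of the carboxylate. The resulting ester can later be cleaved by acid while methyl esters survive; no bond to a stereocentre is broken.

Step 6
Reactants: 7 4-methoxybenzyl (1S,5R)-1-(tert-butyldimethylsilyloxy)-5-hydroxycyclohex-3-ene-1-carboxylate
Product: 8 4-methoxybenzyl (S)-1-(tert-butyldimethylsilyloxy)-5-oxocyclohex-3-ene-1-carboxylate (ring C enone: C11 ketone, C8=C9)
Conditions: Dess–Martin periodinane, NaHCO3, CH2Cl2, rt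
Reagents that add atoms: none
Why: Dess–Martin oxidation of the allylic alcohol gives the conjugated enone under buffered, near-neutral conditions, which avoids β-elimination of the C13 silyloxy group.

Step 7
Reactants: 8 ring C enone; 9 1-methoxy-1-(trimethylsilyloxy)ethene
Product: 10 ring C silyl enol ether (C11 OTMS, C9=C11) with the C8 CH2CO2Me arm cis to the C13 OTBS group
Conditions: 9 (1.5 equiv), TMSOTf (5 mol %), CH2Cl2, −78 °C; Et3N
Reagents that add atoms: none
Why: Mukaiyama–Michael addition with silyl transfer, which gives the C9=C11 enol ether regiodefined. The nucleophile should add axially to C8 in the half-chair that keeps the larger C13 ester pseudo-equatorial, that is syn to the pseudo-axial C13 oxygen, setting C8 cis to OTBS and trans to the carboxyl carbon.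

Step 8
Reactants: 10 ring C silyl enol ether; 11 methyl 2-bromo-3-iodobenzoate
Product: 12 ring C ketone: C11 oxo, C9 2-bromo-3-(methoxycarbonyl)phenyl trans to the C8 CH2CO2Me arm, C13 OTBS and 4-methoxybenzyl ester
Conditions: Pd2(dba)3 (2.5 mol %), P(t-Bu)3 (10 mol %), Bu3SnF (1.5 equiv), toluene, 85 °C
Reagents that add atoms: none
Why: Palladium-catalysed α-arylation of a silyl enol ether through its tin enolate (fluoride-driven Si to Sn exchange) arylates C9 only. Zerovalent palladium inserts into C–I far faster than into the flanked C–Br, and the α-aryl ketone equilibrates to the diequatorial trans arrangement of aryl group and arm.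

Step 9
Reactants: 12 ring C ketone
Product: 14 C11 axial benzoate of ketone 12 (benzoyloxy cis to the C13 ester carbon and the C9 aryl group), via lithium alkoxide 13 (not isolated)
Conditions: LiBH(s-Bu)3, THF, −78 °C; then PhCOCl, DMAP, −78 → 0 °C
Reagents that add atoms: benzoyl chloride, O=C(Cl)c1ccccc1
Why: The bulky hydride attacks the C11 carbonyl from the equatorial side because the axial C13 ester blocks the axial path, giving the axial alkoxide, which is acylated before it can lactonise onto the ester. The axial benzoate removes the only other syn-axial hydrogen that the future C13 carbenoid could reach.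

Step 10
Reactants: 14 C11 axial benzoate
Product: 15 C13 carboxylic acid (C13 OTBS, C11 benzoate, C9 aryl, C8 CH2CO2Me arm)
Conditions: TFA, Et3SiH, CH2Cl2, 0 °C
Reagents that add atoms: none
Why: Acidolysis of the 4-methoxybenzyl ester through the stabilised benzyl cation, which the silane reduces. Methyl esters, benzoate, aryl bromide and the hindered tertiary silyl ether should survive the short exposure.

Step 11
Reactants: 15 C13 carboxylic acid; 16 trimethylsilyldiazomethane
Product: 18 ring C diazomethyl ketone (C13 OTBS; C11 axial benzoate; C9 aryl; C8 CH2CO2Me arm), via acid chloride 17 (not isolated)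
Conditions: (COCl)2, DMF (cat.), CH2Cl2, 0 °C → rt; evaporate; 16 (2.2 equiv), THF/MeCN, 0 °C → rt
Reagents that add atoms: none
Why: Acylation of the diazo carbon by the acid chloride (Arndt–Eistert-type diazo ketone synthesis) with loss of the silyl group as TMSCl; the excess reagent takes up HCl, so the silyl ether is not exposed to acid.

Step 12
Reactants: 18 ring C diazomethyl ketone
Product: 19 bicyclo[3.2.1]octan-16-one (rings C and D): quaternary C8 with CH2CO2Me arm, C9 aryl, C11 benzoate, C13 OTBS
Conditions: Rh2(OAc)4 (2 mol %), CH2Cl2, 40 °C, slow addition of 18 (final 5 mM)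
Reagents that add atoms: none
Why: Rh2(OAc)4 removes N2 from 18 to give an electrophilic rhodium carbenoid at C15, which inserts into the C8–H bond through a three-centre, hydride-transfer-like transition state and releases the catalyst. The closest known reaction type is the dirhodium-catalysed 1,5 C–H insertion of α-diazo ketones to cyclopentanones. Ring D closes by bridging two 1,3-diaxial positions of the ring C chair (axial acyl on C13, axial hydrogen on C8) through a five-membered transition-state ring, which gives the bicyclo[3.2.1]octane. The new quaternary stereocentre C8 forms with retention, so its configuration is that of the C–H bond set in step 7, and the chair is locked by the equatorial C8 arm and C9 aryl group. Site selectivity is needed because this C–H bond is tertiary but electron-poor (β to the ester); it is secured by design, since the axial benzoate on C11 removes the only other syn-axial hydrogen five atoms from C15, H9 lies on the opposite face, and the C6 hydrogens are α to an ester and would need a six-membered transition state. The bulky silyl ether keeps the C13 oxygen from ylide formation, its methyl groups could react only through a six-membered ring, and slow addition at high dilution suppresses carbene dimerisation. The C16 ketone that results is the handle for the methylenation in step 23.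

Step 13
Reactants: 19 bicyclo[3.2.1]octan-16-one
Product: 20 C16 ethylene ketal of 19
Conditions: TMSOCH2CH2OTMS, TMSOTf (10 mol %), CH2Cl2, −20 °C
Reagents that add atoms: 1,2-bis(trimethylsilyloxy)ethane, C[Si](C)(C)OCCO[Si](C)(C)C
Why: Silyl-triflate-catalysed ketalisation (Noyori conditions) is driven by Si–O bond formation and works on hindered ketones at low temperature. The ketal prevents the C15 enolate from competing for the aryl palladium in step 14 and protects C16 in step 19.

Step 14
Reactants: 20 C16 ethylene ketal
Product: 21 tetracyclic diester: ring B closed by the C5–C6 bond, aromatic ring A with C19 methyl ester, C7 methyl ester on the face of H9, C11 benzoate, C13 OTBS, C16 ketal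
Conditions: Pd2(dba)3 (2.5 mol %), P(t-Bu)3 (10 mol %), LiHMDS (2.2 equiv), toluene, 70 °C; NH4Cl
Reagents that add atoms: none
Why: Intramolecular palladium-catalysed α-arylation of the ester enolate (Buchwald–Hartwig type) joins C6 to C5. The arm and the aryl group are gauche on ring C, so the five-membered ring is within reach. C6 is epimerisable and should settle, here or in steps 15 and 18, with C7 pseudo-axial on the H9 face, away from the peri C19 ester and from the seven-membered ring fused on the other face.

Step 15
Reactants: 21 tetracyclic diester
Product: 22 C11 alcohol (axial hydroxyl) of the tetracyclic diester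
Conditions: NaOMe (0.5 equiv), MeOH, 40 °C
Reagents that add atoms: none
Why: Methoxide transesterification removes the benzoate as methyl benzoate; the two methyl esters exchange degenerately and C6 equilibrates.

Step 16
Reactants: 22 C11 alcohol
Product: 23 C11 O-(imidazol-1-ylthiocarbonyl) derivative of 22
Conditions: 1,1'-thiocarbonyldiimidazole, DMAP (cat.), ClCH2CH2Cl, 70 °C
Reagents that add atoms: 1,1'-thiocarbonyldiimidazole, S=C(n1ccnc1)n1ccnc1
Why: Thioacylation of the secondary alcohol, the first stage of a Barton–McCombie deoxygenation; no base strong enough to disturb the esters is used.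

Step 17
Reactants: 23 C11 thiocarbonylimidazolide
Product: 24 11-deoxy tetracyclic diester (C11 CH2)
Conditions: Bu3SnH, AIBN (cat.), toluene, 100 °C
Reagents that add atoms: none
Why: Barton–McCombie radical deoxygenation. With the aryl bromide already consumed the stannyl radical has no competing site, and the secondary C11 radical should be reduced faster than it can rearrange.

Step 18
Reactants: 24 11-deoxy tetracyclic diester
Product: 25 tetracyclic diacid (C7 and C19 acids, C7 on the face of H9)
Conditions: KOH, MeOH/H2O (3:1), 65 °C; HCl to pH 3
Reagents that add atoms: potassium hydroxide, [K+].[OH-]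
Why: Saponification of both methyl esters. The benzylic ester at C6 epimerises faster than it hydrolyses, so the carboxylate is fixed in the thermodynamic configuration that directs step 19.

Step 19
Reactants: 25 tetracyclic diacid
Product: 26 4-methyl-1,4-dihydro diacid (C2=C3 and C5=C10; C18 methyl anti to C7, C19 acid syn to C7)
Conditions: Li, NH3(l)/THF, −78 °C; MeI, −78 → −33 °C; NH4Cl
Reagents that add atoms: methyl iodide, CI
Why: Birch reductive alkylation of the benzoate: two-electron reduction with protonation at C1 leaves the C4 enediolate, which is methylated at C4. The pseudo-axial C7 carboxylate on C6 shields its own face, so methyl should enter anti to it and set C4 with C19 on the H9 face.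

Step 20
Reactants: 26 4-methyl-1,4-dihydro diacid
Product: 27 19,10-lactone keto acid (Δ2 alkene, C16 ketone, C13 OTBS; C7 acid still cis to C4)
Conditions: TFA, CH2Cl2, 0 °C → rt; then H2O
Reagents that add atoms: water, O
Why: Acid-mediated lactonisation of the β,γ-unsaturated acid: protonation of C5=C10 at C5 and capture of the tertiary C10 cation by the C19 carboxyl on its own face (anti addition) give the lactone oxygen syn to H9 and H5 anti to it. The less strained 19,10-lactone is preferred over closure from C7, and the aqueous acid also hydrolyses the ketal.

Step 21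
Reactants: 27 19,10-lactone keto acid; 16 trimethylsilyldiazomethane
Product: 29 methyl ester of the keto lactone with C7 trans to C4 (target C6 configuration), via C6-epimeric methyl ester 28 (not isolated)
Conditions: 16, MeOH/toluene, 0 °C; then NaOMe, MeOH, 60 °C; AcOH
Reagents that add atoms: none
Why: Esterification by diazomethane released in situ from 16 and methanol, then reversible enolisation of the ester under methoxide. This moves C7 from the crowded position cis to the quaternary C4 to the trans position, the configuration of the target.

Step 22
Reactants: 29 keto lactone methyl ester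
Product: 30 2,3-cis-diol (both hydroxyls anti to the lactone bridge) of the keto lactone methyl ester
Conditions: OsO4 (2 mol %), NMO, acetone/H2O, rt; Na2SO3
Reagents that add atoms: N-methylmorpholine N-oxide, C[N+]1([O-])CCOCC1; water, O
Why: Catalytic syn dihydroxylation (Upjohn conditions). The two-atom lactone bridge covers one face of C2=C3, so OsO4 should add from the opposite, exo face and set C2 and C3 together.

Step 23
Reactants: 30 2,3-diol keto lactone methyl ester
Product: 31 16-methylene diol methyl ester (C13 OTBS)
Conditions: Zn, CH2Br2, TiCl4, THF; CH2Cl2, 0 °C → rt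
Reagents that add atoms: dibromomethane, BrCBr
Why: Takai–Lombardo methylenation with the zinc–titanium gem-dimetallic reagent is non-basic and ketone-selective. The ester and lactone are left alone, and the β-hydroxy lactone is not exposed to the retro-aldol epimerisation that a phosphorus ylide could cause.

Step 24
Reactants: 31 16-methylene diol methyl ester
Product: 32 13-O-TBS ether of the target acid
Conditions: LiSPr, HMPA, rt
Reagents that add atoms: none
Why: SN2 demethylation of the hindered ester by thiolate at the methyl carbon; no acyl attack occurs, so the lactone, C3 and C6 keep their configuration.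

Step 25
Reactants: 32 13-O-TBS ether of the target acid
Product: 33 target CNP0265952.3
Conditions: HF (48 % aq.), MeCN, 0 °C → rt
Reagents that add atoms: none
Why: Fluoride-assisted cleavage of the tertiary silyl ether under mildly acidic conditions that should leave the allylic tertiary alcohol and exocyclic alkene unrearranged.

## Compound list

1 | (−)-quinic acid | C1[C@H]([C@H]([C@@H](C[C@@]1(C(=O)O)O)O)O)O | starting material
2 | quinide, (1S,3R,4R,5R)-1,3,4-trihydroxy-6-oxabicyclo[3.2.1]octan-7-one | O[C@]1(C(=O)O2)C[C@@H]2[C@H](O)[C@H](O)C1 | intermediate
3 | quinide 3,4-O-thiocarbonate | O[C@]1(C(=O)O2)C[C@@H]2[C@@H]3OC(=S)O[C@@H]3C1 | intermediate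
4 | (1S,5R)-1-hydroxy-6-oxabicyclo[3.2.1]oct-3-en-7-one | O[C@]1(C(=O)O2)C[C@@H]2C=CC1 | intermediate
5 | (1S,5R)-1-(tert-butyldimethylsilyloxy)-6-oxabicyclo[3.2.1]oct-3-en-7-one | CC(C)(C)[Si](C)(C)O[C@]1(C(=O)O2)C[C@@H]2C=CC1 | intermediate
6 | lithium (1S,5R)-1-(tert-butyldimethylsilyloxy)-5-hydroxycyclohex-3-ene-1-carboxylate | CC(C)(C)[Si](C)(C)O[C@]1(C(=O)[O-])C[C@@H](O)C=CC1.[Li+] | intermediate
7 | 4-methoxybenzyl (1S,5R)-1-(tert-butyldimethylsilyloxy)-5-hydroxycyclohex-3-ene-1-carboxylate | CC(C)(C)[Si](C)(C)O[C@]1(C(=O)OCc2ccc(OC)cc2)C[C@@H](O)C=CC1 | intermediate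
8 | 4-methoxybenzyl (S)-1-(tert-butyldimethylsilyloxy)-5-oxocyclohex-3-ene-1-carboxylate | CC(C)(C)[Si](C)(C)O[C@]1(C(=O)OCc2ccc(OC)cc2)CC(=O)C=CC1 | intermediate
9 | 1-methoxy-1-(trimethylsilyloxy)ethene | C=C(OC)O[Si](C)(C)C | starting material
10 | ring C silyl enol ether, C8 CH2CO2Me arm cis to C13 OTBS | CC(C)(C)[Si](C)(C)O[C@]1(C(=O)OCc2ccc(OC)cc2)CC(O[Si](C)(C)C)=C[C@H](CC(=O)OC)C1 | intermediate
11 | methyl 2-bromo-3-iodobenzoate | COC(=O)c1cccc(I)c1Br | starting material
12 | ring C ketone, C9 aryl trans to C8 arm | CC(C)(C)[Si](C)(C)O[C@]1(C(=O)OCc2ccc(OC)cc2)CC(=O)[C@@H](c2cccc(C(=O)OC)c2Br)[C@H](CC(=O)OC)C1 | intermediate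
13 | lithium C11 alkoxide (axial, cis to the C13 ester) | CC(C)(C)[Si](C)(C)O[C@]1(C(=O)OCc2ccc(OC)cc2)C[C@@H]([O-])[C@@H](c2cccc(C(=O)OC)c2Br)[C@H](CC(=O)OC)C1.[Li+] | intermediate
14 | C11 axial benzoate, 4-methoxybenzyl ester | CC(C)(C)[Si](C)(C)O[C@]1(C(=O)OCc2ccc(OC)cc2)C[C@@H](OC(=O)c2ccccc2)[C@@H](c2cccc(C(=O)OC)c2Br)[C@H](CC(=O)OC)C1 | intermediate
15 | C13 carboxylic acid | CC(C)(C)[Si](C)(C)O[C@]1(C(=O)O)C[C@@H](OC(=O)c2ccccc2)[C@@H](c2cccc(C(=O)OC)c2Br)[C@H](CC(=O)OC)C1 | intermediate
16 | trimethylsilyldiazomethane | C[Si](C)(C)C=[N+]=[N-] | starting material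
17 | C13 acid chloride | CC(C)(C)[Si](C)(C)O[C@]1(C(=O)Cl)C[C@@H](OC(=O)c2ccccc2)[C@@H](c2cccc(C(=O)OC)c2Br)[C@H](CC(=O)OC)C1 | intermediate
18 | ring C diazomethyl ketone (key-step precursor; C11 axial benzoate as spectator) | CC(C)(C)[Si](C)(C)O[C@]1(C(=O)C=[N+]=[N-])C[C@@H](OC(=O)c2ccccc2)[C@@H](c2cccc(C(=O)OC)c2Br)[C@H](CC(=O)OC)C1 | intermediate
19 | bicyclo[3.2.1]octan-16-one, rings C and D (key-step product) | O=C1C[C@@]2(CC(=O)OC)C[C@]1(O[Si](C)(C)C(C)(C)C)C[C@@H](OC(=O)c3ccccc3)[C@H]2c1cccc(C(=O)OC)c1Br | intermediate
20 | C16 ethylene ketal of 19 | O1CCOC12C[C@@]3(CC(=O)OC)C[C@]2(O[Si](C)(C)C(C)(C)C)C[C@@H](OC(=O)c4ccccc4)[C@H]3c2cccc(C(=O)OC)c2Br | intermediate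
21 | tetracyclic diester, ring B closed, C11 benzoate | O1CCOC12C[C@@]34C[C@]2(O[Si](C)(C)C(C)(C)C)C[C@@H](OC(=O)c2ccccc2)[C@H]3c2cccc(C(=O)OC)c2[C@@H]4C(=O)OC | intermediate
22 | tetracyclic diester, C11 alcohol | O1CCOC12C[C@@]34C[C@]2(O[Si](C)(C)C(C)(C)C)C[C@@H](O)[C@H]3c2cccc(C(=O)OC)c2[C@@H]4C(=O)OC | intermediate
23 | tetracyclic diester, C11 O-(imidazol-1-ylthiocarbonyl) | O1CCOC12C[C@@]34C[C@]2(O[Si](C)(C)C(C)(C)C)C[C@@H](OC(=S)n2ccnc2)[C@H]3c2cccc(C(=O)OC)c2[C@@H]4C(=O)OC | intermediate
24 | 11-deoxy tetracyclic diester | O1CCOC12C[C@@]34C[C@]2(O[Si](C)(C)C(C)(C)C)CC[C@H]3c2cccc(C(=O)OC)c2[C@@H]4C(=O)OC | intermediate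
25 | tetracyclic diacid | O1CCOC12C[C@@]34C[C@]2(O[Si](C)(C)C(C)(C)C)CC[C@H]3c2cccc(C(=O)O)c2[C@@H]4C(=O)O | intermediate
26 | 4-methyl-1,4-dihydro diacid | O1CCOC12C[C@@]34C[C@]2(O[Si](C)(C)C(C)(C)C)CC[C@H]3C2=C([C@@H]4C(=O)O)[C@@](C)(C(=O)O)C=CC2 | intermediate
27 | 19,10-lactone keto acid, C7 cis to C4 | O=C1C[C@@]23C[C@]1(O[Si](C)(C)C(C)(C)C)CC[C@H]2[C@]12CC=C[C@](C)(C(=O)O1)[C@@H]2[C@@H]3C(=O)O | intermediate
28 | methyl ester of 27, C7 cis to C4 | O=C1C[C@@]23C[C@]1(O[Si](C)(C)C(C)(C)C)CC[C@H]2[C@]12CC=C[C@](C)(C(=O)O1)[C@@H]2[C@@H]3C(=O)OC | intermediate
29 | keto lactone methyl ester, C7 trans to C4 | O=C1C[C@@]23C[C@]1(O[Si](C)(C)C(C)(C)C)CC[C@H]2[C@]12CC=C[C@](C)(C(=O)O1)[C@@H]2[C@H]3C(=O)OC | intermediate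
30 | 2,3-diol keto lactone methyl ester | O=C1C[C@@]23C[C@]1(O[Si](C)(C)C(C)(C)C)CC[C@H]2[C@]12C[C@@H](O)[C@@H](O)[C@](C)(C(=O)O1)[C@@H]2[C@H]3C(=O)OC | intermediate
31 | 16-methylene diol methyl ester, 13-O-TBS | C=C1C[C@@]23C[C@]1(O[Si](C)(C)C(C)(C)C)CC[C@H]2[C@]12C[C@@H](O)[C@@H](O)[C@](C)(C(=O)O1)[C@@H]2[C@H]3C(=O)OC | intermediate
32 | 13-O-TBS ether of the target acid | C=C1C[C@@]23C[C@]1(O[Si](C)(C)C(C)(C)C)CC[C@H]2[C@]12C[C@@H](O)[C@@H](O)[C@](C)(C(=O)O1)[C@@H]2[C@H]3C(=O)O | intermediate
33 | CNP0265952.3 | C=C1C[C@@]23C[C@]1(O)CC[C@H]2[C@]12C[C@@H](O)[C@@H](O)[C@](C)(C(=O)O1)[C@@H]2[C@H]3C(=O)O | target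

## Step count and least certain steps

Total step count: 25. Longest linear sequence: 25 steps (1 to 33); 9, 11 and 16 enter as purchased reagents.

Step 12 (key step). The most likely failure is diversion of the carbenoid before it reaches C8–H, by dimerisation, by attack on a silyl methyl C–H bond or on the benzoate oxygen. The C8–H bond is the only one in reach, but the ester two carbons away makes it a poor hydride donor. The fallback changes the carbenoid class and sets out from 15. Its acid chloride 17 would be added to the lithium enolate of methyl acetate (LDA, MeOAc, THF, −78 °C) to give the β-keto ester F1. Diazo transfer (4-acetamidobenzenesulfonyl azide, Et3N, MeCN) would give the α-diazo β-keto ester F2. Its longer-lived and more discriminating carbenoid (Rh2(OAc)4, CH2Cl2, 40 °C) should insert into the same C8–H bond to give the C15 methoxycarbonyl ketone F3. Krapcho dealkoxycarbonylation (LiCl, wet DMSO, 130 °C) would remove the extra ester and return to the route at 19.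

Step 7. The most likely failure is poor facial selectivity, with the nucleophile entering syn to the ester rather than syn to the silyloxy group, since the two C13 substituents differ only modestly in size. The fallback reverses which atom enters C8 and sets out from 10, whichever C8 epimer predominates. Saegusa–Ito oxidation (Pd(OAc)2, MeCN) would give the 3-substituted enone F4 with C8 planar. Rhodium-catalysed conjugate hydrosilylation (Et3SiH, RhCl(PPh3)3) would then deliver hydrogen, not carbon, to C8 and give the triethylsilyl enol ether F5, so that the same facial preference that misplaced the arm now places it correctly. Arylation of F5 under the conditions of step 8 returns to the route at 12.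

Step 8. The most likely failure is slow coupling at the hindered secondary carbon next to C8 with an ortho-disubstituted aryl palladium. Prolonged heating with fluoride would then allow enolate equilibration toward C12 with β-elimination of the silyloxy group, or erosion of the iodine-over-bromine selectivity. The fallback makes the C9–aryl bond at the sp2 stage and sets out from 8. α-Iodination (I2, pyridine, CH2Cl2) would give the 2-iodo enone F6. Negishi coupling (Pd(PPh3)4, THF, rt) with the arylzinc chloride F7, made from 11 by iodine–magnesium exchange (i-PrMgCl·LiCl, −40 °C) and ZnCl2, would give the 2-aryl enone F8. Mukaiyama–Michael addition of 9 (TMSOTf cat., CH2Cl2, −78 °C) would give the silyl enol ether F9, and mild acid (HCl, THF/H2O) would return to the route at 12, with C9 settling trans to the arm.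

Step 19. The most likely failure is poor or reversed facial selectivity of the methylation, because C4 is controlled only by the C7 carboxylate on the neighbouring ring. Methylation syn to C7 would lead, after step 20, to the lactone on the face opposite H9.

Step 21. The most likely failure is incomplete epimerisation, because H6 lies on the concave face under the C15–C16 bridge and methoxide may instead open the lactone reversibly. The fallback equilibrates an acid derivative under non-alkoxide conditions and sets out from 27. Heating with Ac2O and NaOAc (110 °C) would form the acetic mixed anhydride and equilibrate C6 through its enol to the mixed anhydride F10 with C7 trans to C4. Quenching with MeOH and DMAP returns to the route at 29.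

## Further compounds

F1 | step 12 | C13 β-keto methyl ester (C13–CO–CH2–CO2Me) analogue of 18 | CC(C)(C)[Si](C)(C)O[C@]1(C(=O)CC(=O)OC)C[C@@H](OC(=O)c2ccccc2)[C@@H](c2cccc(C(=O)OC)c2Br)[C@H](CC(=O)OC)C1
F2 | step 12 | α-diazo β-keto ester | CC(C)(C)[Si](C)(C)O[C@]1(C(=O)C(=[N+]=[N-])C(=O)OC)C[C@@H](OC(=O)c2ccccc2)[C@@H](c2cccc(C(=O)OC)c2Br)[C@H](CC(=O)OC)C1
F3 | step 12 | C15 methoxycarbonyl derivative of 19 | O=C1C(C(=O)OC)[C@@]2(CC(=O)OC)C[C@]1(O[Si](C)(C)C(C)(C)C)C[C@@H](OC(=O)c3ccccc3)[C@H]2c1cccc(C(=O)OC)c1Br
F4 | step 7 | 3-substituted ring C enone (C8=C9, arm on C8) | CC(C)(C)[Si](C)(C)O[C@]1(C(=O)OCc2ccc(OC)cc2)CC(=O)C=C(CC(=O)OC)C1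
F5 | step 7 | triethylsilyl enol ether analogue of 10 | CC(C)(C)[Si](C)(C)O[C@]1(C(=O)OCc2ccc(OC)cc2)CC(O[Si](CC)(CC)CC)=C[C@H](CC(=O)OC)C1
F6 | step 8 | 2-iodo enone (iodine on C9) | CC(C)(C)[Si](C)(C)O[C@]1(C(=O)OCc2ccc(OC)cc2)CC(=O)C(I)=CC1
F7 | step 8 | [2-bromo-3-(methoxycarbonyl)phenyl]zinc chloride | COC(=O)c1cccc([Zn]Cl)c1Br
F8 | step 8 | 2-aryl enone (aryl on C9) | CC(C)(C)[Si](C)(C)O[C@]1(C(=O)OCc2ccc(OC)cc2)CC(=O)C(c2cccc(C(=O)OC)c2Br)=CC1
F9 | step 8 | C9-aryl trimethylsilyl enol ether with C8 arm | CC(C)(C)[Si](C)(C)O[C@]1(C(=O)OCc2ccc(OC)cc2)CC(O[Si](C)(C)C)=C(c2cccc(C(=O)OC)c2Br)[C@H](CC(=O)OC)C1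
F10 | step 21 | acetic mixed anhydride of the C6-equilibrated acid | O=C1C[C@@]23C[C@]1(O[Si](C)(C)C(C)(C)C)CC[C@H]2[C@]12CC=C[C@](C)(C(=O)O1)[C@@H]2[C@H]3C(=O)OC(C)=O
A1 | alternative 1 | α-methyl β-keto ester tethered at C10 of the ring B cyclopentene | C=C1C[C@@]23C[C@]1(OC(C)=O)CC[C@H]2C(CCC(=O)C(C)C(=O)OC)=C[C@H]3C(=O)OC
A2 | alternative 1 | 3-oxo lactone with the complete ring system | C=C1C[C@@]23C[C@]1(OC(C)=O)CC[C@H]2[C@]12CCC(=O)[C@](C)(C(=O)O1)[C@@H]2[C@H]3C(=O)OC
A3 | alternative 2 | spiro B/D keto iodide (C13 ketone, C12 iodide) | CC(C)(C)[Si](C)(C)OC[C@@H]1C[C@@]2(CC1=O)[C@@H](CCI)[C@]13C[C@@H](OC(C)(C)O4)[C@@H]4[C@](C)(C(=O)O1)[C@@H]3[C@H]2C(=O)OC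
A4 | alternative 2 | pentacyclic C13 alcohol with C16 silyloxymethyl group | CC(C)(C)[Si](C)(C)OC[C@@H]1C[C@@]23C[C@]1(O)CC[C@H]2[C@]12C[C@@H](OC(C)(C)O4)[C@@H]4[C@](C)(C(=O)O1)[C@@H]2[C@H]3C(=O)OC
A5 | alternative 3 | C10 ketone with tethered C4=C5 propenyl group on C6 | C=C1C[C@]2(C[C@]1(O[Si](C)(C)C(C)(C)C)CC[C@H]2C(=O)CC(OC)OC)[C@@H](/C=C/C)C(=O)OC
A6 | alternative 3 | lactone cis-fused to ring B with C10 dimethoxyethyl arm | C=C1C[C@@]23C[C@]1(O[Si](C)(C)C(C)(C)C)CC[C@H]2[C@]2(CC(OC)OC)OC(=O)[C@@H](C)[C@@H]2[C@H]3C(=O)OC
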